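The numbers in the tables were computed from invented constants.

At 2.0 h, the time of reading, I wanted the average length of the chains in the flask.

| setting | beta | delta | zeta | flask |
|---|---|---|---|---|
| E | 0.28 M | 0.44 M | 0.20 M | 0.20 M |
| D | 4 mM | 4 mM | 4 mM | 4.00 mM |
| L | 20 mM | 20 mM | 40 mM | 20 mM |
| remark | run made earlier | run made earlier | run made earlier |  |
| time |  |  |  | 2.0 h |

| run | time / min | G / % | E / % |
|---|---|---|---|
| beta | 12.0 | 15.4 | 83.8 |
| beta | 30.0 | 32.2 | 65.7 |
| beta | 60.0 | 47.2 | 51.6 |
| beta | 90.0 | 53.3 | 44.5 |
| delta | 8.00 | 13.0 | 86.0 |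
| delta | 20.0 | 30.2 | 68.4 |
| delta | 40.0 | 49.6 | 48.6 |
| delta | 90.0 | 67.5 | 30.3 |
| zeta | 8.00 | 16.4 | 81.7 |
| zeta | 20.0 | 31.4 | 67.0 |
| zeta | 40.0 | 39.1 | 59.1 |
| zeta | 90.0 | 40.2 | 56.9 |

(readings scatter by 0.5 percentage points)

- the average divides the monomer in chains by the number of chains begun, living and dead together
- the numbers in the tables scatter by 0.5 percentage points (one standard deviation)
- what may be going on: D + E -> X; G + Q -> E + Q; E -> Z; E + L -> Q + G; E + Q -> G + Q
- the earlier runs do not show the number of chains; that part of a forecast is a guess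

* whether the average number of monomer units in a chain (chains begun, living or dead) reaches 20 by 2.0 h (no / yes)
* average number of monomer units in a chain (chains begun, living or dead) at 2.0 h

In the zeta run, E read 59.1% at 40.0 min and 56.9% at 90.0 min, so I took the last reading as a floor (the equilibrium monomer concentration):

c(E)floor = 56.9% × 0.20 M = 0.114 M

Of the E above this floor, I let D take its share one for one and counted the rest as going into chains. I guessed one chain per L, since the runs do not show the number of chains:

n = (c(E) charged − c(E)floor − c(D) charged) / c(L) charged = 4.11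

This n, the units I expected each chain to hold once E had reached the floor, was my first reckoning for the flask.

One number was not enough, though. The beta run has n = 8.11, but its G reading at 90.0 min gave 7.46 per L charged. In the beta readings, the height of E above the floor shrank 2.84-fold over the last 30.0 min. The flask was charged with the same c(L) as the beta run, 20 mM, so I assumed one more such step for it: at 2.0 h that left a shortfall of 2.81%, and I reckoned 3.99 for the flask, less than 20.

The forecast said no to reaching 20 and gave 4, between 3.6 and 4.6: “Chains are about 20 mM, giving an average near 4, far below 20.”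

The flask gave no, with 3.96 units per chain.

    D + E → X (k = 23.0 L mol⁻¹ min⁻¹)
    G + Q → E + Q, rate k2*[Q] as long as [G] is above zero (k = 0.170 min⁻¹)
    E → Z (k = 1.20 × 10⁻⁴ min⁻¹)
    E + L → Q + G (k = 0.580 L mol⁻¹ min⁻¹)
    E + Q → G + Q, rate k5*[Q]*[E] (k = 1.50 L mol⁻¹ min⁻¹)

At 2.0 h the flask held Q at 0.0200 M, with 0.00841% of its L left. For the neighbour flask charged with 0.50 M of E, n is 19.1, and the same shortfall brings it to 18.6. That flask gave 18.5.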